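The runs were computed from invented constants; the scatter is artificial.

A slow fall runs through the late readings: in the delta run X sinks from 49.6% at 6.00 h to 42.4% at 12.0 h, so something takes X away while crystals D stand in that run.

| setting | delta | gamma | flask |
|---|---|---|---|
| Q | 0.050 M | 0.075 M | 0.10 M |
| E | 4.7 mM (held) | 4.7 mM (held) | 4.7 mM (held) |
| L | 1 mM | 1 mM | 1.0 mM |
| remark | run made earlier | run made earlier |  |
| time |  |  | 10 h |

| run | time / h | X / % | D / % |
|---|---|---|---|
| delta | 2.00 | 35.2 | 29.8 |
| delta | 4.00 | 47.1 | 42.8 |
| delta | 6.00 | 49.6 | 45.8 |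
| delta | 8.00 | 48.5 | 45.5 |
| delta | 10.0 | 45.5 | 42.4 |
| delta | 12.0 | 42.4 | 39.8 |
| gamma | 1.00 | 22.0 | 17.3 |
| gamma | 1.50 | 30.3 | 26.0 |
| gamma | 2.50 | 42.0 | 38.4 |
| gamma | 4.00 | 51.8 | 49.4 |
| gamma | 8.00 | 59.4 | 57.0 |
| gamma | 12.0 | 57.4 | 54.8 |

(readings scatter by 0.3 percentage points)

1. the X and D together standing at 10 h, as a percentage of the Q charged
2. concentration of G in solution at 10 h, in percent of saturation

- what is said of X includes D
- D is a solid; its amount is given per volume of the solution
- at the start none of E is in solution
- G is what E becomes in solution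

The quantity to follow is the missing amount at 10 h, a mass-balance deficit: the Q charged minus X (D counted in it), with any Q left over inside it. The delta run misses 27.2 mM. The gamma run has no reading at that time, so the mean of its readings at 8.00 h and 12.0 h stands in, and it misses 31.2 mM. Such a mean is open to doubt, but in the delta run the same mean gives 45.5% against the reading 45.5%.

A steady loss would be simpler. The delta run falls by 0.763 mM/h late on, yet over 10 h that makes 7.63 mM, less than the deficit, so the late rate run back to the start falls short and the deficit itself is kept.

Between the runs the charge rose by 25.0 mM and the deficit by 4.00 mM, which is less. That gives the marginal loss, the deficit gained per unit of extra Q charged: 0.158. Is a straight line fair? X minus D reads 1.55 mM in the delta run at 10.0 h and 1.95 mM in the gamma run at 12.0 h, close together although charges and times both differ, but the line stays an estimate from two runs. The line gives this flask a deficit of 35.2 mM, hence 64.8% for X and D.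

The forecast, from the same runs, says 65% for X and D and 95% for G, reckoning “with a loss largely independent of charge”.

The flask gives 64.2% for X and D, with G at 93.8% of saturation.

    E ⇌ G, rate k1*(csat - [G]) (kL = 47.0 /h)
    X ⇌ Z (K = 27.0, k = 2.10 /h)
    G ⇌ J (K = 390, k = 3.20 /h)
    Q + G + L → L + X (k = 1.00 × 10⁵ /M²/h)
    D ⇌ X, rate k5*(cs5 - [X]) while solid is left; crystals form when [X] > cs5 (solubility = 1.60 mM, k = 6.60 /h)

In the flask at 10.0 h Z stands at 34.3% and Q at 1.49%, and the deficit is 35.8 mM against the 35.2 mM reckoned. The marginal loss 0.158 carries down to a neighbour flask charged with 0.025 M of Q: its deficit comes to 23.3 mM, leaving 6.80% for X and D. That neighbour holds Z at 90.9% and X at 7.85%.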